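**Retrosynthetic overview**
1. The target comes from its tetra-MOM ether by one acidic deprotection; all four phenols stay masked until then.
2. Ring C is closed last through the C3–C4 bond: a carbene-derived acyl anion (Breslow intermediate) of the ring A aldehyde attacks a tethered, racemic α-aryloxy aldehyde, with dynamic kinetic resolution setting C2 and C3 together.
3. The dialdehyde comes from a Mitsunobu ether coupling (O1–C2) of a fully substituted ring A salicylaldehyde with a ring B benzylic alcohol carrying a silyl-protected CH2OH (the future C3), then desilylation and oxidation.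
4. The ring A aldehyde comes from 2-methoxyresorcinol by MOM protection, Ir-catalysed C–H borylation/oxidation, ortho-C-prenylation and ortho-formylation; the ring B alcohol comes from hydroquinone by MOM protection, ortho-lithiation and addition to TBSOCH2CHO.
5. Ring order: rings A and B are bought as arenes and elaborated separately; ring C is formed in the key step.

The sense of induction by the triazolium salt is not assigned in advance; both antipodes are sold, and a test run shows which gives the (2R,3R) product. The ring B carbinol and the three compounds made from it before the key step are racemic.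

**Step 1**
Reactants: 1 2-methoxybenzene-1,3-diol (2-methoxyresorcinol)
Product: 2 2-methoxy-1,3-bis(methoxymethoxy)benzene
Conditions: NaH (2.4 equiv), MOMCl (2.4 equiv), DMF, 0 °C → rt
Reagents that add atoms: chloromethyl methyl ether (MOMCl), COCCl
Why: Williamson-type O-alkylation of both sodium phenoxides by the α-chloro ether (MOM protection); no stereocentre is involved.

**Step 2**
Reactants: 2 2-methoxy-1,3-bis(methoxymethoxy)benzene
Product: 4 4-methoxy-3,5-bis(methoxymethoxy)phenol, via arylboronic pinacol ester 3 (not isolated)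
Conditions: [Ir(OMe)(cod)]2 (1.5 mol %), 4,4′-di-tert-butyl-2,2′-bipyridine (3 mol %), B2pin2 (1.0 equiv), THF, 80 °C; then 30% aq H2O2, 2 M NaOH, 0 °C → rt, one pot
Reagents that add atoms: hydrogen peroxide, OO (the phenol oxygen); bis(pinacolato)diboron, CC1(C)OB(OC1(C)C)B1OC(C)(C)C(C)(C)O1 (boron of intermediate 3 only)
Why: sterically controlled Ir-catalysed aromatic C–H borylation (Hartwig–Miyaura type) hits the only C–H without an ortho substituent (para to OMe), and basic peroxide oxidation of the C–B bond gives the phenol that will become O1.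

**Step 3**
Reactants: 4 4-methoxy-3,5-bis(methoxymethoxy)phenol; 5 1-bromo-3-methylbut-2-ene (prenyl bromide)
Product: 6 4-methoxy-3,5-bis(methoxymethoxy)-2-(3-methylbut-2-en-1-yl)phenol
Conditions: NaH (1.05 equiv), toluene, 0 °C → rt; then 5 (1.0 equiv), rt, 16 h
Reagents that add atoms: none
Why: ortho-selective C-alkylation of a sodium phenoxide as a tight ion pair in a non-polar solvent; the para position is blocked by OMe and the two ortho carbons are equivalent, so only one mono-C-prenyl product can form.

**Step 4**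
Reactants: 6 4-methoxy-3,5-bis(methoxymethoxy)-2-(3-methylbut-2-en-1-yl)phenol
Product: 8 2-hydroxy-5-methoxy-4,6-bis(methoxymethoxy)-3-(3-methylbut-2-en-1-yl)benzaldehyde, via ortho-hydroxymethyl phenol 7 (not isolated)
Conditions: MgCl2 (2 equiv), Et3N (4 equiv), paraformaldehyde (6 equiv), MeCN, reflux, 4 h; dilute citric acid work-up
Reagents that add atoms: formaldehyde (from paraformaldehyde), C=O
Why: Casnati–Skattebøl ortho-formylation, in which the magnesium phenoxide delivers formaldehyde to the single free ortho carbon and the benzylic alkoxide 7 is oxidised by a second formaldehyde through Oppenauer-type hydride transfer.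

**Step 5**
Reactants: 9 benzene-1,4-diol (hydroquinone)
Product: 10 1,4-bis(methoxymethoxy)benzene
Conditions: NaH (2.4 equiv), MOMCl (2.4 equiv), DMF, 0 °C → rt
Reagents that add atoms: chloromethyl methyl ether (MOMCl), COCCl
Why: Williamson-type MOM protection of both phenols, which also installs the directing groups for the next step.

**Step 6**
Reactants: 10 1,4-bis(methoxymethoxy)benzene; 11 2-[(tert-butyldimethylsilyl)oxy]acetaldehyde
Product: 13 rac-1-[2,5-bis(methoxymethoxy)phenyl]-2-[(tert-butyldimethylsilyl)oxy]ethan-1-ol, via aryllithium 12 (not isolated)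
Conditions: n-BuLi (1.1 equiv), THF, 0 °C, 1 h; then 11, −78 → 0 °C; H2O
Reagents that add atoms: n-butyllithium, [Li]CCCC (lithium of intermediate 12 only)
Why: OMOM-directed ortho-lithiation (directed ortho metalation) followed by 1,2-addition to the aldehyde; the carbinol forms racemic, which is harmless because this centre becomes configurationally labile before it is fixed in step 10.

**Step 7**
Reactants: 8 2-hydroxy-5-methoxy-4,6-bis(methoxymethoxy)-3-(3-methylbut-2-en-1-yl)benzaldehyde; 13 rac-1-[2,5-bis(methoxymethoxy)phenyl]-2-[(tert-butyldimethylsilyl)oxy]ethan-1-ol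
Product: 14 rac-2-{1-[2,5-bis(methoxymethoxy)phenyl]-2-[(tert-butyldimethylsilyl)oxy]ethoxy}-5-methoxy-4,6-bis(methoxymethoxy)-3-(3-methylbut-2-en-1-yl)benzaldehyde
Conditions: PPh3 (1.5 equiv), DIAD (1.5 equiv), toluene, 0 °C → rt
Reagents that add atoms: none
Why: Mitsunobu etherification, in which the acidic salicylaldehyde phenol (the only free OH of 8) displaces the oxyphosphonium of the secondary benzylic alcohol to form the O1–C2 bond; the product is racemic.

**Step 8**
Reactants: 14 (silyl ether from step 7)
Product: 15 rac-2-{1-[2,5-bis(methoxymethoxy)phenyl]-2-hydroxyethoxy}-5-methoxy-4,6-bis(methoxymethoxy)-3-(3-methylbut-2-en-1-yl)benzaldehyde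
Conditions: Bu4NF (1.2 equiv), AcOH (1.2 equiv), THF, 0 °C → rt
Reagents that add atoms: none
Why: fluoride-driven Si–O cleavage (desilylation), buffered so that the aryl aldehyde and the MOM acetals are untouched.

**Step 9**
Reactants: 15 (primary alcohol from step 8)
Product: 16 rac-2-{1-[2,5-bis(methoxymethoxy)phenyl]-2-oxoethoxy}-5-methoxy-4,6-bis(methoxymethoxy)-3-(3-methylbut-2-en-1-yl)benzaldehyde
Conditions: Dess–Martin periodinane (1.3 equiv), CH2Cl2, 0 °C → rt; short silica pad, used the same day
Reagents that add atoms: none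
Why: Dess–Martin oxidation stops at the aldehyde under neutral conditions and tolerates the prenyl alkene, the MOM acetals and the aryl aldehyde.

**Step 10 (key step)**
Reactants: 16 (racemic dialdehyde from step 9)
Product: 17 (2R,3R)-2-[2,5-bis(methoxymethoxy)phenyl]-3-hydroxy-6-methoxy-5,7-bis(methoxymethoxy)-8-(3-methylbut-2-en-1-yl)-2,3-dihydro-4H-chromen-4-one (2,3-trans)
Conditions: cis-2-(pentafluorophenyl)-5a,10b-dihydro-4H,6H-indeno[2,1-b][1,2,4]triazolo[4,3-d][1,4]oxazin-2-ium tetrafluoroborate (15 mol %, enantiomer chosen for the configuration of 17), Et3N (1.0 equiv), 4 Å MS, toluene (0.05 M), 23 °C, argon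
Reagents that add atoms: none
Why: Proposed new method: the triazolylidene adds to the ring A aldehyde to give a Breslow intermediate (acyl anion at the future C4) that attacks the tethered aldehyde carbon (future C3) in a 6-exo cyclisation, joining two carbonyl carbons that are both electrophilic, closing ring C and releasing the carbene; because the α-aryl-α-aryloxy aldehyde epimerises through its enol under Et3N, both enantiomers of 16 funnel through the matched transition state (2-aryl pseudo-equatorial, aldehyde face fixed by the indane wall of the catalyst), a dynamic kinetic resolution that sets C2 (R) and C3 (R) together as the diequatorial trans isomer, which is also the thermodynamic one; the α-branched α-oxy aldehyde is a reluctant Breslow donor but an activated acceptor, which should direct the chemoselectivity; the closest known reaction types are the enantioselective intramolecular crossed aldehyde–ketone benzoin cyclisation to 3-hydroxychroman-4-ones and dynamic kinetic resolutions in carbene-catalysed intermolecular cross-benzoin reactions.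

**Step 11**
Reactants: 17 (tetra-MOM flavanonol from step 10)
Product: 18 (2R,3R)-2-(2,5-dihydroxyphenyl)-3,5,7-trihydroxy-6-methoxy-8-(3-methylbut-2-en-1-yl)-2,3-dihydro-4H-chromen-4-one (CNP0287732.1)
Conditions: 3 M aq HCl–MeOH (1:5), 45 °C, 3 h, argon
Reagents that add atoms: none
Why: acid-catalysed acetal exchange with methanol removes all four MOM groups, while the aryl methyl ether, the prenyl group and the ketol survive dilute acid at this temperature and neither stereocentre enolises or ionises appreciably.

**Compound list**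
1 | 2-methoxybenzene-1,3-diol (2-methoxyresorcinol) | COc1c(O)cccc1O | starting material
2 | 2-methoxy-1,3-bis(methoxymethoxy)benzene | COCOc1cccc(OCOC)c1OC | intermediate
3 | 2-[4-methoxy-3,5-bis(methoxymethoxy)phenyl]-4,4,5,5-tetramethyl-1,3,2-dioxaborolane (formed in the flask) | COCOc1cc(B2OC(C)(C)C(C)(C)O2)cc(OCOC)c1OC | intermediate
4 | 4-methoxy-3,5-bis(methoxymethoxy)phenol | COCOc1cc(O)cc(OCOC)c1OC | intermediate
5 | 1-bromo-3-methylbut-2-ene (prenyl bromide) | CC(C)=CCBr | starting material
6 | 4-methoxy-3,5-bis(methoxymethoxy)-2-(3-methylbut-2-en-1-yl)phenol | COCOc1cc(O)c(CC=C(C)C)c(OCOC)c1OC | intermediate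
7 | 2-(hydroxymethyl)-4-methoxy-3,5-bis(methoxymethoxy)-6-(3-methylbut-2-en-1-yl)phenol (formed in the flask as its magnesium salt) | COCOc1c(CO)c(O)c(CC=C(C)C)c(OCOC)c1OC | intermediate
8 | 2-hydroxy-5-methoxy-4,6-bis(methoxymethoxy)-3-(3-methylbut-2-en-1-yl)benzaldehyde | COCOc1c(C=O)c(O)c(CC=C(C)C)c(OCOC)c1OC | intermediate
9 | benzene-1,4-diol (hydroquinone) | Oc1ccc(O)cc1 | starting material
10 | 1,4-bis(methoxymethoxy)benzene | COCOc1ccc(OCOC)cc1 | intermediate
11 | 2-[(tert-butyldimethylsilyl)oxy]acetaldehyde | CC(C)(C)[Si](C)(C)OCC=O | starting material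
12 | [2,5-bis(methoxymethoxy)phenyl]lithium (formed in the flask) | [Li]c1cc(OCOC)ccc1OCOC | intermediate
13 | rac-1-[2,5-bis(methoxymethoxy)phenyl]-2-[(tert-butyldimethylsilyl)oxy]ethan-1-ol | CC(C)(C)[Si](C)(C)OCC(O)c1cc(OCOC)ccc1OCOC | intermediate
14 | rac-2-{1-[2,5-bis(methoxymethoxy)phenyl]-2-[(tert-butyldimethylsilyl)oxy]ethoxy}-5-methoxy-4,6-bis(methoxymethoxy)-3-(3-methylbut-2-en-1-yl)benzaldehyde | COCOc1c(C=O)c(OC(CO[Si](C)(C)C(C)(C)C)c2cc(OCOC)ccc2OCOC)c(CC=C(C)C)c(OCOC)c1OC | intermediate
15 | rac-2-{1-[2,5-bis(methoxymethoxy)phenyl]-2-hydroxyethoxy}-5-methoxy-4,6-bis(methoxymethoxy)-3-(3-methylbut-2-en-1-yl)benzaldehyde | COCOc1c(C=O)c(OC(CO)c2cc(OCOC)ccc2OCOC)c(CC=C(C)C)c(OCOC)c1OC | intermediate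
16 | rac-2-{1-[2,5-bis(methoxymethoxy)phenyl]-2-oxoethoxy}-5-methoxy-4,6-bis(methoxymethoxy)-3-(3-methylbut-2-en-1-yl)benzaldehyde | COCOc1c(C=O)c(OC(C=O)c2cc(OCOC)ccc2OCOC)c(CC=C(C)C)c(OCOC)c1OC | intermediate
17 | (2R,3R)-2-[2,5-bis(methoxymethoxy)phenyl]-3-hydroxy-6-methoxy-5,7-bis(methoxymethoxy)-8-(3-methylbut-2-en-1-yl)-2,3-dihydro-4H-chromen-4-one | COc1c(OCOC)c(CC=C(C)C)c2c(c1OCOC)C(=O)[C@H](O)[C@@H](c1cc(OCOC)ccc1OCOC)O2 | intermediate
18 | (2R,3R)-2-(2,5-dihydroxyphenyl)-3,5,7-trihydroxy-6-methoxy-8-(3-methylbut-2-en-1-yl)-2,3-dihydro-4H-chromen-4-one | COc1c(O)c(CC=C(C)C)c2c(c1O)C(=O)[C@H](O)[C@@H](c1cc(O)ccc1O)O2 | target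

**Totals**
Total step count: 11. Longest linear sequence: 9 (steps 1, 2, 3, 4, 7, 8, 9, 10, 11).

**Steps most likely to fail, and fallbacks**

Step 10. The ring A aldehyde is di-ortho-substituted and electron-rich, so it may be a poor acyl donor. The aliphatic aldehyde could instead form a Breslow intermediate and expel the ring A phenoxide, or its enol could add to the aryl aldehyde in a 5-exo aldol. The dynamic kinetic resolution is also untested. The fallback sets out from 16 and comes back at 17. It keeps the union of the two carbonyl carbons at C3–C4 but uses a ketyl instead of a Breslow intermediate. SmI2 (2.2 equiv, THF/t-BuOH, −78 °C) reduces the aryl aldehyde of 16 to its ketyl, which adds to the tethered aldehyde in a pinacol cyclisation and gives the chromane-3,4-diol F1 as a racemic stereoisomer mixture. Activated MnO2 (CH2Cl2, rt) oxidises only the benzylic C4 carbinol, and brief Et3N treatment equilibrates C3 to give the racemic trans ketol F2. Preparative HPLC on a chiral phase (amylose tris(3,5-dimethylphenylcarbamate)) then delivers the (2R,3R)-enantiomer, which is 17.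

Step 7. The phenol of 8 is flanked by CHO and prenyl and is hydrogen-bonded, and the electron-rich benzylic oxyphosphonium may ionise or lose its neighbouring MOM group. The fallback sets out from 12 (with 8 as the partner) and comes back at 16, bypassing 14 and 15. Aryllithium 12 is quenched with ethyl glyoxylate (THF, −78 °C) to give the hydroxy ester F3. MsCl and Et3N (CH2Cl2, 0 °C) convert it into the mesylate F4. The potassium phenoxide of 8 (K2CO3, acetone, rt) displaces the mesylate at this activated α-carbonyl benzylic carbon and gives the aryl ether ester F5. i-Bu2AlH (4 equiv, CH2Cl2, −78 → 0 °C) reduces both the ester and the aryl aldehyde to the diol F6. Dess–Martin periodinane (2.6 equiv) oxidises both carbinols and returns 16.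

Step 3. O-prenylation and double C-prenylation compete with the wanted mono-C-alkylation. The fallback sets out from 4 and comes back at 6. Compound 4 is O-alkylated with 3-chloro-3-methylbut-1-yne (K2CO3, KI, acetone, reflux) to give the 1,1-dimethylpropargyl ether F7. Semi-hydrogenation (H2, Pd/CaCO3 poisoned with Pb(OAc)2, quinoline, EtOAc) gives the 1,1-dimethylallyl ether F8. Heating (N,N-diethylaniline, 130 °C) triggers the aromatic Claisen rearrangement, which transposes the allyl unit and delivers the prenyl group to the ortho carbon, giving 6 without O/C ambiguity.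

**Further compounds**
F1 | step 10 | rac-2-[2,5-bis(methoxymethoxy)phenyl]-6-methoxy-5,7-bis(methoxymethoxy)-8-(3-methylbut-2-en-1-yl)chromane-3,4-diol (stereoisomer mixture) | COc1c(OCOC)c(CC=C(C)C)c2c(c1OCOC)C(O)C(O)C(c1cc(OCOC)ccc1OCOC)O2
F2 | step 10 | racemic trans-(2R*,3R*)-2-[2,5-bis(methoxymethoxy)phenyl]-3-hydroxy-6-methoxy-5,7-bis(methoxymethoxy)-8-(3-methylbut-2-en-1-yl)-2,3-dihydro-4H-chromen-4-one (17 plus its (2S,3S)-enantiomer) | COc1c(OCOC)c(CC=C(C)C)c2c(c1OCOC)C(=O)C(O)C(c1cc(OCOC)ccc1OCOC)O2
F3 | step 7 | rac-ethyl 2-[2,5-bis(methoxymethoxy)phenyl]-2-hydroxyacetate | CCOC(=O)C(O)c1cc(OCOC)ccc1OCOC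
F4 | step 7 | rac-ethyl 2-[2,5-bis(methoxymethoxy)phenyl]-2-[(methylsulfonyl)oxy]acetate | CCOC(=O)C(OS(C)(=O)=O)c1cc(OCOC)ccc1OCOC
F5 | step 7 | rac-ethyl 2-[2,5-bis(methoxymethoxy)phenyl]-2-[2-formyl-4-methoxy-3,5-bis(methoxymethoxy)-6-(3-methylbut-2-en-1-yl)phenoxy]acetate | CCOC(=O)C(Oc1c(C=O)c(OCOC)c(OC)c(OCOC)c1CC=C(C)C)c1cc(OCOC)ccc1OCOC
F6 | step 7 | rac-2-[2,5-bis(methoxymethoxy)phenyl]-2-[2-(hydroxymethyl)-4-methoxy-3,5-bis(methoxymethoxy)-6-(3-methylbut-2-en-1-yl)phenoxy]ethan-1-ol | OCC(Oc1c(CO)c(OCOC)c(OC)c(OCOC)c1CC=C(C)C)c1cc(OCOC)ccc1OCOC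
F7 | step 3 | 2-methoxy-1,3-bis(methoxymethoxy)-5-[(2-methylbut-3-yn-2-yl)oxy]benzene | COCOc1cc(OC(C)(C)C#C)cc(OCOC)c1OC
F8 | step 3 | 2-methoxy-1,3-bis(methoxymethoxy)-5-[(2-methylbut-3-en-2-yl)oxy]benzene | COCOc1cc(OC(C)(C)C=C)cc(OCOC)c1OC
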